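The earlier runs and the new flask were generated by integration with made-up constants, and the scatter is random.

The target of Monday's run cannot all have stayed in solution: its last reading puts 93.0% of the charge in crystals, out of 97.1% of target.

| flask | substrate | reagent in the second phase | remark | time | volume of the second phase over the first |
|---|---|---|---|---|---|
| Saturday's | 0.050 M | 0.105 M | run made earlier |  |  |
| Wednesday's | 0.075 M | 0.105 M | run made earlier |  |  |
| Monday's | 0.10 M | 0.21 M | run made earlier |  |  |
| flask | 0.10 M | 0.105 M |  | 15 min | 0.50 |

| run | time / min | target / % | crystals / % |
|---|---|---|---|
| Saturday's | 2.50 | 98.3 | 94.1 |
| Saturday's | 5.00 | 98.0 | 90.9 |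
| Saturday's | 8.00 | 96.4 | 91.1 |
| Saturday's | 10.0 | 95.6 | 89.1 |
| Saturday's | 12.0 | 93.9 | 89.8 |
| Wednesday's | 1.00 | 78.5 | 72.8 |
| Wednesday's | 3.00 | 98.4 | 93.7 |
| Wednesday's | 6.00 | 97.5 | 96.3 |
| Wednesday's | 8.00 | 98.9 | 94.7 |
| Wednesday's | 12.0 | 96.1 | 92.9 |
| Monday's | 1.00 | 98.1 | 91.4 |
| Monday's | 3.00 | 100.4 | 95.0 |
| Monday's | 6.00 | 98.7 | 96.9 |
| Monday's | 8.00 | 96.4 | 93.9 |
| Monday's | 12.0 | 97.1 | 93.0 |

(readings scatter by 1 percentage point)

- amounts and yields of target count product in the second phase and crystals too
- in the second phase: reagent in the second phase, product in the second phase; everything else is in the first
- charges count per volume of the first phase; a concentration in a rate is the amount of a species over the volume of its own phase; every rate counts per litre of the first phase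
- given per volume of solution although it is solid: crystals
- the earlier runs were read with a standard deviation of 1 percentage point
- steps that have been proposed: substrate + reagent in the reaction phase -> target; crystals <-> target; target <-> product in the second phase; reagent in the reaction phase <-> reagent in the second phase; target -> decomposed product
- the earlier runs hold the two phases in the same ratio of volumes as the flask asked about

- amount of target and product in the second phase and crystals together at 15 min, in percent of the substrate charged
- concentration of target in solution at 15 min, in percent of saturation

The flask can be built up one process at a time. With the main step alone, 0.10 M of substrate meets 0.105 M of reagent, so substrate is the limiting reagent and the total can reach 100% of the charge. Wednesday's run, on the same reagent charge but with less substrate, reads 98.4% at 3.00 min, and the flask has 15 min, so this reckoning assumes that conversion in the flask is complete.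

Adding crystals takes nothing out of the total, since they count as target, and the gap between target and crystals at the last readings of the earlier runs averages 0.00285 M, far below the charge of the flask. That gap, read with the scatter of the readings, holds both the dissolved target and the product in the second phase.

Adding decomposition finally moves the number. Replacing the falling curves of the earlier runs by their mean slope, from near each peak to the last reading, gives a reading of 2.63 × 10⁻⁴ M/min. This is the drain, the molar amount of total target lost per minute while crystals stand, a zero-order loss. Counting it also through the first 1.00 min, when Wednesday's run still reads 78.5%, may err by about 0.263% of the flask's charge. Over 15 min the drain takes 3.95% of the flask's charge, so this reckoning gives 96.1%.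

The forecast gives 95.8% for the total, 0.30 percentage points below this reckoning, and 100% of saturation, and holds the loss “roughly zero order because only saturated dissolved target decomposes”.

The flask gives 95.9% at 15 min, with the solution at 99.5% of saturation and 93.4% as crystals. Decomposed product stands at 4.03% against the 3.95% of the drain.

    substrate + reagent in the reaction phase → target (k = 2.09 /M/s)
    crystals ⇌ target, rate k2*(cs2 - [target]) while solid is left; crystals form when [target] > cs2 (solubility = 2.10 mM, k = 0.375 /s)
    target ⇌ product in the second phase, rate k3*([target] - [product in the second phase]/K3) per volume of the first phase (partition coefficient = 0.450, kL = 0.00901 /s)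
    reagent in the reaction phase ⇌ reagent in the second phase, rate k4*([reagent in the reaction phase] - [reagent in the second phase]/K4) per volume of the first phase (partition coefficient = 1.38, kL = 0.0172 /s)
    target → decomposed product (k = 0.00189 /s)

For this flask, the crystals are a shelter: the total stays high because little target dissolves, and the same flask with target free to stay dissolved holds 27.6% instead of 95.9%. Read at 1.0 h, the drain takes 15.8% from the same flask and leaves 84.2%. The computed neighbour holds 85.3%, with 14.7% decomposed.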